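**Plan**
- Ring B carries C2' (OH) and C3' (prenyl) side by side, next to the C4' methoxy group. A C2'–C3' aryne polarised by that methoxy group can therefore take up oxygen at C2' and, after a [3,3] shift, carbon at C3'.
- Retrosynthetic cuts, in order: the 7-O-MOM acetal; the C2'–O and C3'–CH2 bonds together (aryne plus 2-methylbut-3-en-2-ol); the C2'–OTf/C3'–Si pair (back to a silylated aryl carbamate); the C4 methylene and C3 centre (back to an isoflavone); the C3–C1' bond (3-iodochromone plus ring B boronate).
- Forward: ring C closes first, by iodocyclisation of an enaminone on the ring A acetophenone. Ring B, already silylated by two directed lithiations, is joined by Suzuki coupling. The chromone is reduced to the chroman, and ring B is then turned into the silyl triflate. The aryne step closes no ring.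
- Stereochemistry: the single (3R) centre comes from Ru-catalysed asymmetric transfer hydrogenation of the isoflavone with dynamic kinetic resolution, using the (R,R)-TsDPEN ligand. The C4 carbinol formed with it is removed afterwards.

Key step: step 12

Remark: the SMILES descriptor corresponds to (3R), the only stereocentre. Compounds 1, 5 and 17 are taken as purchasable.

**Step 1**
Reactants: 1 1-(2,4-dihydroxy-6-methoxyphenyl)ethanone
Product: 2 1-[2-hydroxy-6-methoxy-4-(methoxymethoxy)phenyl]ethanone
Conditions: MOMCl (1.1 equiv), K2CO3, acetone, 0 °C to rt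
Reagents that add atoms: chloromethyl methyl ether, COCCl
Why: Williamson-type O-alkylation should cap only the 4-hydroxyl, which is para to the acetyl group and free, because the 2-hydroxyl is tied up in a hydrogen bond to the ketone.

**Step 2**
Reactants: 2 1-[2-hydroxy-6-methoxy-4-(methoxymethoxy)phenyl]ethanone
Product: 3 (E)-3-(dimethylamino)-1-[2-hydroxy-6-methoxy-4-(methoxymethoxy)phenyl]prop-2-en-1-one
Conditions: Me2NCH(OMe)2, PhMe, 95 °C
Reagents that add atoms: N,N-dimethylformamide dimethyl acetal, COC(OC)N(C)C
Why: Condensation of the methyl ketone with the amide acetal (enaminone formation) should give the vinylogous amide with loss of two methanol.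

**Step 3**
Reactants: 3 (E)-3-(dimethylamino)-1-[2-hydroxy-6-methoxy-4-(methoxymethoxy)phenyl]prop-2-en-1-one
Product: 4 3-iodo-5-methoxy-7-(methoxymethoxy)-4H-chromen-4-one
Conditions: I2, pyridine, CHCl3, rt; aq. Na2S2O3
Reagents that add atoms: iodine, II
Why: Iodination of the enaminone alpha carbon, attack of the phenol on the iminium carbon and loss of dimethylamine (iodocyclisation to a 3-iodochromone) should close ring C, with pyridine keeping the medium non-acidic for the MOM acetal.

**Step 4**
Reactants: 5 3-methoxyphenol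
Product: 6 3-methoxyphenyl N,N-diethylcarbamate
Conditions: Et2NCOCl, K2CO3, MeCN, reflux
Reagents that add atoms: N,N-diethylcarbamoyl chloride, CCN(CC)C(Cl)=O
Why: O-Carbamoylation of the phenol installs the strongest oxygen-based directing group for ortho-lithiation, and it also protects the future 2'-oxygen through to step 10.

**Step 5**
Reactants: 6 3-methoxyphenyl N,N-diethylcarbamate
Product: 8 3-methoxy-2-(trimethylsilyl)phenyl N,N-diethylcarbamate, via 2-lithio carbamate 7 (not isolated)
Conditions: s-BuLi, TMEDA, THF, −78 °C; then TMSCl, −78 °C to rt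
Reagents that add atoms: chlorotrimethylsilane, C[Si](C)(C)Cl
Why: Directed ortho-metalation should occur at the carbon between the carbamate and the methoxy group, which both activate it, and TMSCl traps the aryllithium at −78 °C before an anionic Fries shift can start.

**Step 6**
Reactants: 8 3-methoxy-2-(trimethylsilyl)phenyl N,N-diethylcarbamate
Product: 10 3-methoxy-6-(4,4,5,5-tetramethyl-1,3,2-dioxaborolan-2-yl)-2-(trimethylsilyl)phenyl N,N-diethylcarbamate, via 6-lithio silyl carbamate 9 (not isolated)
Conditions: s-BuLi, TMEDA, THF, −78 °C; then i-PrOBpin, −78 °C to rt; aq. NH4Cl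
Reagents that add atoms: 2-isopropoxy-4,4,5,5-tetramethyl-1,3,2-dioxaborolane, CC(C)OB1OC(C)(C)C(C)(C)O1
Why: With the doubly activated site blocked by silicon, a second directed ortho-metalation should go to the other carbon ortho to the carbamate (the weaker methoxy director loses), and the borate ester traps it (lithiation–borylation).

**Step 7**
Reactants: 4 3-iodo-5-methoxy-7-(methoxymethoxy)-4H-chromen-4-one; 10 3-methoxy-6-(4,4,5,5-tetramethyl-1,3,2-dioxaborolan-2-yl)-2-(trimethylsilyl)phenyl N,N-diethylcarbamate
Product: 11 3-methoxy-6-[5-methoxy-7-(methoxymethoxy)-4-oxo-4H-chromen-3-yl]-2-(trimethylsilyl)phenyl N,N-diethylcarbamate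
Conditions: Pd(PPh3)4 (5 mol %), Na2CO3 (aq.), DME, 80 °C
Reagents that add atoms: none
Why: Suzuki–Miyaura coupling of a 3-iodochromone with an arylboronate is the standard isoflavone synthesis and forms the C3–C1' bond, while the fluoride-free carbonate base leaves the aryl–silicon bond and the carbamate intact.

**Step 8**
Reactants: 11 3-methoxy-6-[5-methoxy-7-(methoxymethoxy)-4-oxo-4H-chromen-3-yl]-2-(trimethylsilyl)phenyl N,N-diethylcarbamate
Product: 13 6-[(3R,4R)-4-hydroxy-5-methoxy-7-(methoxymethoxy)chroman-3-yl]-3-methoxy-2-(trimethylsilyl)phenyl N,N-diethylcarbamate, via racemising isoflavanone 12 (not isolated)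
Conditions: RuCl[(R,R)-TsDPEN](p-cymene) (3 mol %), HCO2H/Et3N (5:2), EtOAc, 40 °C
Reagents that add atoms: none
Why: In this Noyori–Ikariya asymmetric transfer hydrogenation, conjugate reduction gives isoflavanone 12, which racemises through its enol under Et3N while the (R,R) catalyst reduces the 3R ketone faster and delivers hydride trans to the aryl group, so dynamic kinetic resolution should set C3 (R) and C4 (R) together in the cis alcohol.

**Step 9**
Reactants: 13 6-[(3R,4R)-4-hydroxy-5-methoxy-7-(methoxymethoxy)chroman-3-yl]-3-methoxy-2-(trimethylsilyl)phenyl N,N-diethylcarbamate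
Product: 14 3-methoxy-6-[(3R)-5-methoxy-7-(methoxymethoxy)chroman-3-yl]-2-(trimethylsilyl)phenyl N,N-diethylcarbamate
Conditions: H2 (1 atm), 10% Pd/C, EtOH/AcOH (20:1), rt
Reagents that add atoms: none
Why: Catalytic hydrogenolysis of the benzylic C4–O bond, which three ring A oxygen donors activate, should remove the carbinol without touching C3, and the MOM acetal, carbamate and aryl–silicon bond tolerate H2/Pd and dilute acetic acid.

**Step 10**
Reactants: 14 3-methoxy-6-[(3R)-5-methoxy-7-(methoxymethoxy)chroman-3-yl]-2-(trimethylsilyl)phenyl N,N-diethylcarbamate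
Product: 15 3-methoxy-6-[(3R)-5-methoxy-7-(methoxymethoxy)chroman-3-yl]-2-(trimethylsilyl)phenol
Conditions: LiAlH4, THF, 0 °C to reflux; H2O, aq. NaOH
Reagents that add atoms: none
Why: Hydride reduction of the aryl carbamate (addition to the carbonyl, expulsion of the phenoxide) should free the 2'-phenol, since the acetal, the aryl silane and the methyl ethers are inert to LiAlH4.

**Step 11**
Reactants: 15 3-methoxy-6-[(3R)-5-methoxy-7-(methoxymethoxy)chroman-3-yl]-2-(trimethylsilyl)phenol
Product: 16 3-methoxy-6-[(3R)-5-methoxy-7-(methoxymethoxy)chroman-3-yl]-2-(trimethylsilyl)phenyl trifluoromethanesulfonate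
Conditions: PhNTf2, DBU, MeCN, rt
Reagents that add atoms: N-phenylbis(trifluoromethanesulfonimide), O=S(=O)(N(c1ccccc1)S(=O)(=O)C(F)(F)F)C(F)(F)F
Why: O-Triflation of the amidine-generated phenoxide with the mild triflyl donor PhNTf2 should complete the 2-(trimethylsilyl)aryl triflate aryne precursor under conditions that spare the MOM acetal.

**Step 12**
Reactants: 16 3-methoxy-6-[(3R)-5-methoxy-7-(methoxymethoxy)chroman-3-yl]-2-(trimethylsilyl)phenyl trifluoromethanesulfonate; 17 2-methylbut-3-en-2-ol
Product: 21 3-methoxy-6-[(3R)-5-methoxy-7-(methoxymethoxy)chroman-3-yl]-2-(3-methylbut-2-en-1-yl)phenol, via C2'-C3' aryne 18 (not isolated), via aryl 1,1-dimethylallyl ether 19 (not isolated), via ortho-prenyl cyclohexadienone 20 (not isolated)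
Conditions: 17 (6 equiv), KH (1.5 equiv), THF, 0 °C; then 16, CsF (3 equiv), 18-crown-6, THF, 0 °C to rt; then PhMe, 100 °C (sealed tube); aq. NH4Cl
Reagents that add atoms: none
Why: Proposed new method: fluoride attacks silicon and expels triflate to give aryne 18, whose C4' methoxy group flattens the distal carbon C2' and stabilises charge building at C3', so the potassium tert-alkoxide should bond at C2' and the C3' anion is protonated by the excess alcohol (regenerating alkoxide) to give ether 19. Warming should then drive a chair aromatic Claisen [3,3] shift to C3', the only ortho carbon bearing hydrogen, and dienone 20 enolises to phenol 21 with the reversed allyl unit delivered as a prenyl group. The closest known reactions are the O-arylation of alcohols and tert-alkoxides by 3-alkoxyarynes made from 2-(trimethylsilyl)aryl triflates, and the Claisen rearrangement of aryl 1,1-dimethylallyl ethers; joining them in one flask with a tertiary allylic alkoxide is the new part. No ring closes and no stereocentre is created, and the C3–H of the chroman is not acidic enough to epimerise under the alkoxide. The selectivity needed is regiochemical (attack at C2' and not C3'); it rests on the inductive pull of the methoxy group outweighing the bulk of the chromanyl group beside C2', while the MOM ether keeps the ring A phenol from competing as a nucleophile.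

**Step 13**
Reactants: 21 3-methoxy-6-[(3R)-5-methoxy-7-(methoxymethoxy)chroman-3-yl]-2-(3-methylbut-2-en-1-yl)phenol
Product: 22 (3R)-3-[2-hydroxy-4-methoxy-3-(3-methylbut-2-en-1-yl)phenyl]-5-methoxychroman-7-ol
Conditions: 3 M HCl (aq.), MeOH, 40 °C
Reagents that add atoms: none
Why: Acid-catalysed acetal cleavage (transacetalisation to dimethoxymethane) should free the 7-hydroxyl, and dilute acid at 40 °C is expected to be too mild to add the 2'-phenol across the prenyl double bond.

**Compound list**
1 | 1-(2,4-dihydroxy-6-methoxyphenyl)ethanone | CC(=O)c1c(O)cc(O)cc1OC | starting material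
2 | 1-[2-hydroxy-6-methoxy-4-(methoxymethoxy)phenyl]ethanone | CC(=O)c1c(O)cc(OCOC)cc1OC | intermediate
3 | (E)-3-(dimethylamino)-1-[2-hydroxy-6-methoxy-4-(methoxymethoxy)phenyl]prop-2-en-1-one | CN(C)/C=C/C(=O)c1c(O)cc(OCOC)cc1OC | intermediate
4 | 3-iodo-5-methoxy-7-(methoxymethoxy)-4H-chromen-4-one | COc1cc(OCOC)cc2occ(I)c(=O)c12 | intermediate
5 | 3-methoxyphenol | COc1cccc(O)c1 | starting material
6 | 3-methoxyphenyl N,N-diethylcarbamate | CCN(CC)C(=O)Oc1cccc(OC)c1 | intermediate
7 | 2-lithio-3-methoxyphenyl N,N-diethylcarbamate (not isolated) | CCN(CC)C(=O)Oc1cccc(OC)c1[Li] | intermediate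
8 | 3-methoxy-2-(trimethylsilyl)phenyl N,N-diethylcarbamate | CCN(CC)C(=O)Oc1cccc(OC)c1[Si](C)(C)C | intermediate
9 | 6-lithio-3-methoxy-2-(trimethylsilyl)phenyl N,N-diethylcarbamate (not isolated) | CCN(CC)C(=O)Oc1c([Li])ccc(OC)c1[Si](C)(C)C | intermediate
10 | 3-methoxy-6-(4,4,5,5-tetramethyl-1,3,2-dioxaborolan-2-yl)-2-(trimethylsilyl)phenyl N,N-diethylcarbamate | CCN(CC)C(=O)Oc1c(B2OC(C)(C)C(C)(C)O2)ccc(OC)c1[Si](C)(C)C | intermediate
11 | 3-methoxy-6-[5-methoxy-7-(methoxymethoxy)-4-oxo-4H-chromen-3-yl]-2-(trimethylsilyl)phenyl N,N-diethylcarbamate | COc1cc(OCOC)cc2occ(-c3ccc(OC)c([Si](C)(C)C)c3OC(=O)N(CC)CC)c(=O)c12 | intermediate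
12 | 3-methoxy-6-[5-methoxy-7-(methoxymethoxy)-4-oxochroman-3-yl]-2-(trimethylsilyl)phenyl N,N-diethylcarbamate, racemising at C3 (not isolated) | COc1cc(OCOC)cc2OCC(c3ccc(OC)c([Si](C)(C)C)c3OC(=O)N(CC)CC)C(=O)c12 | intermediate
13 | 6-[(3R,4R)-4-hydroxy-5-methoxy-7-(methoxymethoxy)chroman-3-yl]-3-methoxy-2-(trimethylsilyl)phenyl N,N-diethylcarbamate | COc1cc(OCOC)cc2OC[C@@H](c3ccc(OC)c([Si](C)(C)C)c3OC(=O)N(CC)CC)[C@@H](O)c12 | intermediate
14 | 3-methoxy-6-[(3R)-5-methoxy-7-(methoxymethoxy)chroman-3-yl]-2-(trimethylsilyl)phenyl N,N-diethylcarbamate | COc1cc(OCOC)cc2c1C[C@H](c1ccc(OC)c([Si](C)(C)C)c1OC(=O)N(CC)CC)CO2 | intermediate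
15 | 3-methoxy-6-[(3R)-5-methoxy-7-(methoxymethoxy)chroman-3-yl]-2-(trimethylsilyl)phenol | COc1cc(OCOC)cc2c1C[C@H](c1ccc(OC)c([Si](C)(C)C)c1O)CO2 | intermediate
16 | 3-methoxy-6-[(3R)-5-methoxy-7-(methoxymethoxy)chroman-3-yl]-2-(trimethylsilyl)phenyl trifluoromethanesulfonate | COc1cc(OCOC)cc2c1C[C@H](c1ccc(OC)c([Si](C)(C)C)c1OS(=O)(=O)C(F)(F)F)CO2 | intermediate
17 | 2-methylbut-3-en-2-ol | CC(C)(O)C=C | starting material
18 | (3R)-5-methoxy-3-(4-methoxy-2,3-didehydrophenyl)-7-(methoxymethoxy)chroman, the C2'-C3' aryne (not isolated) | COc1cc(OCOC)cc2c1C[C@H](C1=CC=C(OC)C#C1)CO2 | intermediate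
19 | (3R)-5-methoxy-3-[4-methoxy-2-(2-methylbut-3-en-2-yloxy)phenyl]-7-(methoxymethoxy)chroman (not isolated) | COc1cc(OCOC)cc2c1C[C@H](c1ccc(OC)cc1OC(C)(C)C=C)CO2 | intermediate
20 | 3-methoxy-6-[(3R)-5-methoxy-7-(methoxymethoxy)chroman-3-yl]-2-(3-methylbut-2-en-1-yl)cyclohexa-3,5-dien-1-one, both C2 epimers (not isolated) | COc1cc(OCOC)cc2c1C[C@H](C1=CC=C(OC)C(CC=C(C)C)C1=O)CO2 | intermediate
21 | 3-methoxy-6-[(3R)-5-methoxy-7-(methoxymethoxy)chroman-3-yl]-2-(3-methylbut-2-en-1-yl)phenol | COc1cc(OCOC)cc2c1C[C@H](c1ccc(OC)c(CC=C(C)C)c1O)CO2 | intermediate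
22 | (3R)-3-[2-hydroxy-4-methoxy-3-(3-methylbut-2-en-1-yl)phenyl]-5-methoxychroman-7-ol | COc1cc(O)cc2c1C[C@H](c1ccc(OC)c(CC=C(C)C)c1O)CO2 | target

**Step count**
Total: 13 steps. Longest linear sequence: 10 steps (steps 4 to 13; the ring A branch, steps 1 to 3 and then 7 to 13, is equally long).

**Steps most likely to fail**

Step 12. Three things may go wrong. The bulky alkoxide may bond at C3' instead of C2' because of the chromanyl group beside C2', which after rearrangement would place the prenyl group at C2'. The alkoxide may attack the sulfonyl sulfur and merely return phenol 15. The C3' aryl anion may fragment the new ether before it is protonated. The fallback uses known chemistry only and sets out from 15. Fluoride-mediated protodesilylation (Bu4NF, THF, 60 °C) should give 5-methoxy-2-[(3R)-5-methoxy-7-(methoxymethoxy)chroman-3-yl]phenol F1. Copper-catalysed O-alkylation with 3-chloro-3-methylbut-1-yne (CuCl2·2H2O cat., DBU, MeCN, 0 °C) should then give (3R)-5-methoxy-3-[4-methoxy-2-(2-methylbut-3-yn-2-yloxy)phenyl]-7-(methoxymethoxy)chroman F2. Semihydrogenation (H2, Pd/CaCO3 poisoned with Pb(OAc)2, quinoline, EtOAc) delivers ether 19, where the detour rejoins the route. Heating 19 in toluene at 110 °C should effect the same Claisen shift to 21.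

Step 9. The very electron-rich C4 carbinol may ionise under the acidic hydrogenation conditions and lose the C3 proton, and hydrogenation of the resulting isoflav-3-ene would erode the enantiomeric purity. Alternatively the C–O cleavage may be too slow without acid strong enough to endanger the MOM group. The fallback is a radical deoxygenation that avoids a C4 cation and sets out from 13. Treatment with 1,1'-thiocarbonyldiimidazole (DMAP, CH2Cl2, rt) should give O-[(3R,4R)-3-{2-[(diethylcarbamoyl)oxy]-4-methoxy-3-(trimethylsilyl)phenyl}-5-methoxy-7-(methoxymethoxy)chroman-4-yl] 1H-imidazole-1-carbothioate F3. Barton–McCombie reduction at room temperature (Bu3SnH, Et3B, air, PhMe) then returns to the route at 14.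

Step 8. Conjugate hydride transfer to the electron-rich, hindered 5-methoxychromone may be slow, and a sluggish first reduction can spoil the dynamic kinetic resolution and the cis selectivity. The fallback separates the two reductions and sets out from 11. Conjugate reduction with LiBH(s-Bu)3 (THF, −78 °C) should give the racemic isoflavanone 12, which is isolated. The same ruthenium catalyst under HCO2H/Et3N then reduces only the ketone with dynamic kinetic resolution and returns to the route at 13. New compounds on this detour: none F0.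

**Further compounds**
F1 | step 12 | 5-methoxy-2-[(3R)-5-methoxy-7-(methoxymethoxy)chroman-3-yl]phenol | COc1cc(OCOC)cc2c1C[C@H](c1ccc(OC)cc1O)CO2
F2 | step 12 | (3R)-5-methoxy-3-[4-methoxy-2-(2-methylbut-3-yn-2-yloxy)phenyl]-7-(methoxymethoxy)chroman | COc1cc(OCOC)cc2c1C[C@H](c1ccc(OC)cc1OC(C)(C)C#C)CO2
F3 | step 9 | O-[(3R,4R)-3-{2-[(diethylcarbamoyl)oxy]-4-methoxy-3-(trimethylsilyl)phenyl}-5-methoxy-7-(methoxymethoxy)chroman-4-yl] 1H-imidazole-1-carbothioate | COc1cc(OCOC)cc2OC[C@@H](c3ccc(OC)c([Si](C)(C)C)c3OC(=O)N(CC)CC)[C@@H](OC(=S)n3ccnc3)c12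
F0 | step 8 | none | none
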